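The route rests on opening ring D at its D1–D2 bond. Ring D is a phloroglucinol attached through D1 to C5 of the pentasubstituted ring C, so before ring closure the tetra-ortho-oxygenated biaryl bond D1–C5 is only a benzylic C–C bond of a chain. The precursor is a methyl 3,5-dioxohexanoate that carries the permethylated A–O–B–O–C triaryl diether on C6. Methoxide then closes ring D in one operation by Claisen attack of the benzylic C6 carbanion on the ester carbon, and enolisation gives the aromatic triol. Two Ullmann couplings build the diaryl ethers, an acetoacetate dianion supplies the chain, and BBr3 removes the six methyl groups.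

Key step: step 8

Remark: the target has no stereocentre and no stereogenic axis (ring D is symmetric about the C5–D1 bond); salts of phenols and enols and the aryl borates present before aqueous work-up are treated as the protonated compounds and carry no number.

Step 1
Reactants: 1 1,3,5-trimethoxybenzene; 2 methyl chlorooxoacetate
Product: 3 methyl oxo(2,4,6-trimethoxyphenyl)acetate
Conditions: AlCl3 (1.2 equiv), CH2Cl2, −10 → 0 °C; aq. HCl
Reagents that add atoms: none
Why: Friedel–Crafts acylation: the three equivalent ring CH positions of 1 are each activated by two ortho and one para methoxy group, the α-keto ester deactivates the ring against a second acylation, and the low temperature avoids AlCl3-induced cleavage of the ortho methoxy groups.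

Step 2
Reactants: 3 methyl oxo(2,4,6-trimethoxyphenyl)acetate
Product: 4 methyl (2,4,6-trimethoxyphenyl)acetate
Conditions: Et3SiH (4 equiv), CF3CO2H, CH2Cl2, 0 °C → rt
Reagents that add atoms: none
Why: Ionic hydrogenation: the protonated aryl ketone takes hydride from Et3SiH, the benzylic alcohol ionises to a cation stabilised by the 2,4,6-trimethoxyphenyl ring and is reduced again, the ester is inert, and excess silane should outrun arylation of the cation by a second arene.

Step 3
Reactants: 4 methyl (2,4,6-trimethoxyphenyl)acetate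
Product: 6 methyl (3-formyl-2,4,6-trimethoxyphenyl)acetate, via iminium chloride 5 (not isolated)
Conditions: POCl3 (1.5 equiv), DMF, 0 → 60 °C; then H2O
Reagents that add atoms: N,N-dimethylformamide, CN(C)C=O (formyl carbon); water, O (formyl oxygen)
Why: Vilsmeier–Haack formylation: the two remaining ring CH positions of 4 are equivalent and phloroglucinol-like in nucleophilicity, and the iminium group of 5 deactivates the ring against a second attack until water releases the aldehyde.

Step 4
Reactants: 6 methyl (3-formyl-2,4,6-trimethoxyphenyl)acetate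
Product: 8 methyl (3-hydroxy-2,4,6-trimethoxyphenyl)acetate, via aryl formate 7 (not isolated)
Conditions: mCPBA (1.3 equiv), NaHCO3, CH2Cl2, 0 °C → rt; then K2CO3 (cat.), MeOH, 0 °C
Reagents that add atoms: 3-chloroperoxybenzoic acid (mCPBA), OOC(=O)c1cccc(Cl)c1
Why: Baeyer–Villiger (Dakin-type) oxidation: in the Criegee adduct the electron-rich di-ortho-methoxy aryl group migrates in preference to hydrogen to give formate 7, which catalytic K2CO3 in methanol transesterifies to the phenol without changing the methyl ester.

Step 5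
Reactants: 9 3,5-dimethoxyphenol; 10 1,3-dibromo-5-methoxybenzene
Product: 11 1-bromo-3-(3,5-dimethoxyphenoxy)-5-methoxybenzene
Conditions: 10 (3 equiv), CuI (10 mol %), N,N-dimethylglycine hydrochloride (30 mol %), Cs2CO3 (2 equiv), 1,4-dioxane, 90 °C, Ar
Reagents that add atoms: none
Why: Ullmann diaryl ether synthesis: the unhindered phenoxide of 9 couples with one of the two equivalent C–Br bonds of 10, and the threefold excess of 10 (recoverable) keeps the second C–Br bond for step 6.

Step 6
Reactants: 8 methyl (3-hydroxy-2,4,6-trimethoxyphenyl)acetate; 11 1-bromo-3-(3,5-dimethoxyphenoxy)-5-methoxybenzene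
Product: 12 methyl {3-[3-(3,5-dimethoxyphenoxy)-5-methoxyphenoxy]-2,4,6-trimethoxyphenyl}acetate
Conditions: 11 (1.2 equiv), CuI (20 mol %), picolinic acid (40 mol %), K3PO4 (2 equiv), DMSO, 90 °C, Ar
Reagents that add atoms: none
Why: Ullmann coupling under the CuI–picolinic acid conditions used for hindered phenols: the di-ortho-methoxy phenoxide of 8 displaces the unhindered bromide of 11, and anhydrous K3PO4 at 90 °C should leave the methyl ester and the existing diaryl ether intact.

Step 7
Reactants: 12 methyl {3-[3-(3,5-dimethoxyphenoxy)-5-methoxyphenoxy]-2,4,6-trimethoxyphenyl}acetate; 13 methyl acetoacetate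
Product: 15 methyl 6-{3-[3-(3,5-dimethoxyphenoxy)-5-methoxyphenoxy]-2,4,6-trimethoxyphenyl}-3,5-dioxohexanoate, via methyl acetoacetate dianion 14 (not isolated)
Conditions: 13 (3 equiv), LiN(iPr)2 (6 equiv), THF, −78 → 0 °C; then 12, −78 → 0 °C; cold 1 M HCl; crude 15 used at once
Reagents that add atoms: none
Why: Crossed Claisen acylation of an acetoacetate dianion: the terminal carbanion of 14, far more nucleophilic than the internal enolate, adds to the ester of 12 and methoxide leaves, the threefold excess of 14 covering the equivalent consumed in deprotonating the acidic product.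

Step 8
Reactants: 15 methyl 6-{3-[3-(3,5-dimethoxyphenoxy)-5-methoxyphenoxy]-2,4,6-trimethoxyphenyl}-3,5-dioxohexanoate
Product: 17 3'-[3-(3,5-dimethoxyphenoxy)-5-methoxyphenoxy]-2',4',6'-trimethoxy[1,1'-biphenyl]-2,4,6-triol, via cyclohexane-1,3,5-trione 16 (not isolated)
Conditions: NaOMe (6 equiv), degassed MeOH, 65 → 110 °C (sealed), Ar; then 1 M HCl
Reagents that add atoms: none
Why: Methoxide converts 15 into its C3–C5 diketonate and then, reversibly and to a small extent, removes a benzylic C6 proton acidified by the C5 carbonyl and by ring C; the C6 carbanion adds to the C1 ester carbon, whose neighbour C2 is still protonated so that the ester stays electrophilic, and loss of methoxide forms the D1–D2 bond. The reaction is an intramolecular Claisen (Dieckmann-type) condensation of a keto ester, the known base-mediated route from 5-oxo esters to cyclohexane-1,3-diones and from polyketo esters to phloroglucinols. Ring D closes in the 6-(enolendo)-exo-trig mode, which is favoured for enolates. No stereocentre arises, and the new biaryl axis is not stereogenic because ring D is symmetric about it. The step needs C-acylation at C6 to prevail over O-acylation by the C5 enolate oxygen (4-hydroxy-2-pyranone) and over retro-Claisen cleavage: in hot methanolic methoxide the pyranone, an enol ester, should be reopened and drain back, both ketones are masked as enolate, and trione 16 tautomerises to the aromatic phenolate of 17, which cannot revert. The ortho methoxy groups of ring C should not block the closure, because the nucleophilic atom is the exocyclic C6 and the hindered D1–C5 bond already exists.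

Step 9
Reactants: 17 3'-[3-(3,5-dimethoxyphenoxy)-5-methoxyphenoxy]-2',4',6'-trimethoxy[1,1'-biphenyl]-2,4,6-triol
Product: 18 3'-[3-(3,5-dihydroxyphenoxy)-5-hydroxyphenoxy][1,1'-biphenyl]-2,2',4,4',6,6'-hexol (CNP0133338.0)
Conditions: BBr3 (20 equiv), CH2Cl2, −78 °C → rt, Ar; then H2O
Reagents that add atoms: none
Why: Lewis acid cleavage of aryl methyl ethers: BBr3 binds each methoxy oxygen and bromide removes the methyl group by SN2 displacement, whereas the diaryl ether and biaryl bonds offer no sp3 carbon and should survive, and hydrolysis of the aryl borates frees all nine hydroxy groups.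

Compound list
1 | 1,3,5-trimethoxybenzene | COc1cc(OC)cc(OC)c1 | starting material
2 | methyl chlorooxoacetate | COC(=O)C(Cl)=O | starting material
3 | methyl oxo(2,4,6-trimethoxyphenyl)acetate | COC(=O)C(=O)c1c(OC)cc(OC)cc1OC | intermediate
4 | methyl (2,4,6-trimethoxyphenyl)acetate | COC(=O)Cc1c(OC)cc(OC)cc1OC | intermediate
5 | {[3-(2-methoxy-2-oxoethyl)-2,4,6-trimethoxyphenyl]methylidene}dimethylammonium chloride (formed in the flask) | COC(=O)Cc1c(OC)cc(OC)c(C=[N+](C)C)c1OC.[Cl-] | intermediate
6 | methyl (3-formyl-2,4,6-trimethoxyphenyl)acetate | COC(=O)Cc1c(OC)cc(OC)c(C=O)c1OC | intermediate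
7 | methyl [3-(formyloxy)-2,4,6-trimethoxyphenyl]acetate (formed in the flask) | COC(=O)Cc1c(OC)cc(OC)c(OC=O)c1OC | intermediate
8 | methyl (3-hydroxy-2,4,6-trimethoxyphenyl)acetate | COC(=O)Cc1c(OC)cc(OC)c(O)c1OC | intermediate
9 | 3,5-dimethoxyphenol | COc1cc(O)cc(OC)c1 | starting material
10 | 1,3-dibromo-5-methoxybenzene | COc1cc(Br)cc(Br)c1 | starting material
11 | 1-bromo-3-(3,5-dimethoxyphenoxy)-5-methoxybenzene | COc1cc(Br)cc(Oc2cc(OC)cc(OC)c2)c1 | intermediate
12 | methyl {3-[3-(3,5-dimethoxyphenoxy)-5-methoxyphenoxy]-2,4,6-trimethoxyphenyl}acetate | COC(=O)Cc1c(OC)cc(OC)c(Oc2cc(OC)cc(Oc3cc(OC)cc(OC)c3)c2)c1OC | intermediate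
13 | methyl acetoacetate | COC(=O)CC(C)=O | starting material
14 | dilithium dianion of methyl acetoacetate (formed in the flask) | [Li+].[Li+].[CH2-]C(=O)[CH-]C(=O)OC | intermediate
15 | methyl 6-{3-[3-(3,5-dimethoxyphenoxy)-5-methoxyphenoxy]-2,4,6-trimethoxyphenyl}-3,5-dioxohexanoate | COC(=O)CC(=O)CC(=O)Cc1c(OC)cc(OC)c(Oc2cc(OC)cc(Oc3cc(OC)cc(OC)c3)c2)c1OC | intermediate
16 | 2-{3-[3-(3,5-dimethoxyphenoxy)-5-methoxyphenoxy]-2,4,6-trimethoxyphenyl}cyclohexane-1,3,5-trione (formed in the flask) | O=C1CC(=O)C(c2c(OC)cc(OC)c(Oc3cc(OC)cc(Oc4cc(OC)cc(OC)c4)c3)c2OC)C(=O)C1 | intermediate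
17 | 3'-[3-(3,5-dimethoxyphenoxy)-5-methoxyphenoxy]-2',4',6'-trimethoxy[1,1'-biphenyl]-2,4,6-triol | COc1cc(OC)cc(Oc2cc(OC)cc(Oc3c(OC)cc(OC)c(-c4c(O)cc(O)cc4O)c3OC)c2)c1 | intermediate
18 | 3'-[3-(3,5-dihydroxyphenoxy)-5-hydroxyphenoxy][1,1'-biphenyl]-2,2',4,4',6,6'-hexol | Oc1cc(O)cc(Oc2cc(O)cc(Oc3c(O)cc(O)c(-c4c(O)cc(O)cc4O)c3O)c2)c1 | target

Total step count: 9. Longest linear sequence: 8 steps (steps 1–4 and 6–9, from 1 to 18); step 5 is a one-step side branch.

Steps most likely to fail

Step 8. O-acylation by the C5 enolate oxygen may outrun the Claisen closure and park the material as the stabilised pyranone anion, or methoxide may cleave the diketone by retro-Claisen reaction. The fallback sets out from 15 and comes back to the route at 18. Compound 15 is lactonised on purpose (DBU, toluene, reflux) to 6-({3-[3-(3,5-dimethoxyphenoxy)-5-methoxyphenoxy]-2,4,6-trimethoxyphenyl}methyl)-4-hydroxy-2H-pyran-2-one F1. O-Methylation (Me2SO4, K2CO3, acetone, reflux) gives the 4-methoxy-2H-pyran-2-one F2. Heating F2 with NaOMe in MeOH (sealed, about 120 °C) opens the neutral pyranone to methyl (2E)-6-aryl-3-methoxy-5-oxohex-2-enoate F3 (not isolated). F3 has neither a diketonate nor a pyranone anion as resting state, and its ester is held cis to the ketone chain. Its C6 enolate should therefore close ring D, as in the known conversion of 4-methoxy-6-methyl-2-pyranone into 5-methoxyresorcinol. The product is 3'-[3-(3,5-dimethoxyphenoxy)-5-methoxyphenoxy]-2',4,4',6'-tetramethoxy[1,1'-biphenyl]-2,6-diol F4, which BBr3 (conditions of step 9) converts into 18.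

Step 7. The dianion may act as a base toward the benzylic CH2 of 12 (enolisation instead of acyl substitution) and be quenched by the acidic product, so that conversion stalls. The fallback sets out from 12 and comes back at 15. Ester 12 is reduced with iBu2AlH (CH2Cl2, −78 °C) to {3-[3-(3,5-dimethoxyphenoxy)-5-methoxyphenoxy]-2,4,6-trimethoxyphenyl}acetaldehyde F5. Aldol addition of dianion 14 (THF, −78 °C), which should be faster than enolisation of an aldehyde, gives racemic methyl 6-aryl-5-hydroxy-3-oxohexanoate F6. Oxidation with Dess–Martin periodinane (NaHCO3, CH2Cl2, 0 °C → rt) gives 15 and removes the transient stereocentre.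

Step 6. C–O bond formation at the di-ortho-methoxy phenoxide may be slow at 90 °C, leaving time for hydrodebromination of 11 and for base-induced damage to the ester of 8. The fallback sets out from 11 and comes back at 12. Bromine–lithium exchange on 11 (n-BuLi, THF, −78 °C), then B(OiPr)3 and aqueous acid, gives [3-(3,5-dimethoxyphenoxy)-5-methoxyphenyl]boronic acid F7. Oxidative Chan–Lam coupling of F7 with phenol 8 (Cu(OAc)2, pyridine, 4 Å molecular sieves, CH2Cl2, air, rt) should give 12. This coupling is mediated by divalent copper, runs at room temperature with a weak base and is known to accept di-ortho-substituted phenols.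

Further compounds
F1 | step 8 | 6-({3-[3-(3,5-dimethoxyphenoxy)-5-methoxyphenoxy]-2,4,6-trimethoxyphenyl}methyl)-4-hydroxy-2H-pyran-2-one | O=c1cc(O)cc(Cc2c(OC)cc(OC)c(Oc3cc(OC)cc(Oc4cc(OC)cc(OC)c4)c3)c2OC)o1
F2 | step 8 | 6-({3-[3-(3,5-dimethoxyphenoxy)-5-methoxyphenoxy]-2,4,6-trimethoxyphenyl}methyl)-4-methoxy-2H-pyran-2-one | O=c1cc(OC)cc(Cc2c(OC)cc(OC)c(Oc3cc(OC)cc(Oc4cc(OC)cc(OC)c4)c3)c2OC)o1
F3 | step 8 | methyl (2E)-6-{3-[3-(3,5-dimethoxyphenoxy)-5-methoxyphenoxy]-2,4,6-trimethoxyphenyl}-3-methoxy-5-oxohex-2-enoate | COC(=O)/C=C(/OC)CC(=O)Cc1c(OC)cc(OC)c(Oc2cc(OC)cc(Oc3cc(OC)cc(OC)c3)c2)c1OC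
F4 | step 8 | 3'-[3-(3,5-dimethoxyphenoxy)-5-methoxyphenoxy]-2',4,4',6'-tetramethoxy[1,1'-biphenyl]-2,6-diol | COc1cc(O)c(-c2c(OC)cc(OC)c(Oc3cc(OC)cc(Oc4cc(OC)cc(OC)c4)c3)c2OC)c(O)c1
F5 | step 7 | {3-[3-(3,5-dimethoxyphenoxy)-5-methoxyphenoxy]-2,4,6-trimethoxyphenyl}acetaldehyde | O=CCc1c(OC)cc(OC)c(Oc2cc(OC)cc(Oc3cc(OC)cc(OC)c3)c2)c1OC
F6 | step 7 | methyl 6-{3-[3-(3,5-dimethoxyphenoxy)-5-methoxyphenoxy]-2,4,6-trimethoxyphenyl}-5-hydroxy-3-oxohexanoate (racemic) | COC(=O)CC(=O)CC(O)Cc1c(OC)cc(OC)c(Oc2cc(OC)cc(Oc3cc(OC)cc(OC)c3)c2)c1OC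
F7 | step 6 | [3-(3,5-dimethoxyphenoxy)-5-methoxyphenyl]boronic acid | COc1cc(B(O)O)cc(Oc2cc(OC)cc(OC)c2)c1
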